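**Plan**

1. Retrosynthesis first removes the three angelates, the epoxide oxygen and the C-2′ stereocenter (esterification, Shi epoxidation, cross-metathesis, Brown allylation of a 2-substituted acrolein). This leads back to a 5-ethynylcyclohexanone, whose C-3/C-4 cis-diol is cut to an alkene and whose C-1 ketone is cut to an alcohol.
2. In the cyclohexene that remains, the tertiary C-2–O bond and the C-5–C-1′ bond are cis-1,4 on the ring. Closed to a lactone they are the O–C(=O) bridge of a 2-oxabicyclo[2.2.2]oct-5-en-3-one, the retron of a 2-pyranone Diels–Alder reaction.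
3. Cutting C-1–C-2 and C-5–C-6 together gives 6-methyl-2H-pyran-2-one (its C-6 with methyl and ring oxygen becomes C-2, its carbonyl carbon becomes C-1′) and vinylene carbonate (C-1, C-6 and both their oxygens).
4. Forward: the cycloaddition builds the carbocycle inside a bicycle; the lactone is reduced and homologated to an alkyne (a vinyl anchor inert to osmylation); then resolution, ketone, diol, silyl ether; then alkyne to vinylsilane, iodide and enal; then the chain, the esters, the epoxide and desilylation.
5. Stereochemistry: C-2/C-5 from the lactone bridge, C-6 from the endo rule, C-3/C-4 from osmylation anti to the allylic C–O bond, absolute configuration from separation of (S)-O-methylmandelates, C-2′ from the Brown reagent, the epoxide from the Shi catalyst.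

Key step: step 1

Remark: locants C-1 to C-6 are those of the target ring throughout (C-1 ketone carbon, C-2 methyl carbinol carbon, C-5 carbon bearing the side chain) and C-1′ to C-5′ those of the side chain counted from the exo-methylene carbon. Compounds 3 to 6 are racemic and are drawn as the enantiomer that is carried on. Compounds 1 and 2 are taken as commercial.

**Route**

Step 1
Reactants: 1 6-methyl-2H-pyran-2-one; 2 vinylene carbonate
Product: 3 racemic endo lactone carbonate (1-methyl-3-oxo-2-oxabicyclo[2.2.2]oct-5-ene-7,8-diyl carbonate)
Conditions: 2 (5 equiv), CH2Cl2, 12 kbar, 40 °C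
Reagents that add atoms: none
Why: Concerted, suprafacial [4+2] cycloaddition (Diels–Alder reaction of a 2-pyranone) in which pyranone C-6 and C-3 bond to the two alkene carbons of 2 and so form C-1–C-2 and C-5–C-6 of the target ring, the closest known reaction type being thermal and high-pressure Diels–Alder additions of 2-pyranones to alkenes that keep the CO2 bridge. The six-membered carbocycle closes by intermolecular 4π+2π cycloaddition, and because the diene is held s-cis in a ring the product is the 2-oxabicyclo[2.2.2]octene. The bridgeheads C-2 and C-5 are controlled by the bridge itself, which forces the tertiary C–O bond and the C-5–C-1′ bond onto one face of the new ring; C-1 and C-6 stay cis because addition is suprafacial on the cis alkene, and their oxygens lie anti to the lactone bridge (endo, under the diene) by the Alder rule. Regiochemistry is no issue because 2 is symmetrical, so the selectivities needed are endo over exo and cycloaddition without loss of CO2; the first is secured by secondary overlap of the carbonate with the diene, the second by working at 40 °C under pressure instead of at high temperature. No absolute control is expected, so 3 is racemic and is resolved in step 4.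

Step 2
Reactants: 3 racemic endo lactone carbonate
Product: 4 racemic lactol carbonate (anomeric mixture)
Conditions: i-Bu2AlH (1.1 equiv), CH2Cl2, −78 °C; aq. KNaC4H4O6 (Rochelle salt) work-up
Reagents that add atoms: none
Why: Partial reduction of a lactone to the lactol by i-Bu2AlH at low temperature, where the tetrahedral aluminate is stable and the strained bridged lactone should react faster than the cyclic carbonate; no ring stereocenter is touched and the new hemiacetal center is of no consequence.

Step 3
Reactants: 4 racemic lactol carbonate
Product: 6 racemic alkyne triol (4-ethynyl-1-methylcyclohex-5-ene-1,2,3-triol), via lactol triol 5 (not isolated)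
Conditions: dimethyl (1-diazo-2-oxopropyl)phosphonate, K2CO3 (3 equiv), MeOH, 0 °C to rt
Reagents that add atoms: dimethyl (1-diazo-2-oxopropyl)phosphonate (Ohira–Bestmann reagent), COP(=O)(OC)C(=[N+]=[N-])C(C)=O
Why: Ohira–Bestmann (Seyferth–Gilbert) homologation: methoxide first cleaves the cyclic carbonate by transesterification, the lactol opens to the hydroxy aldehyde, and the diazomethylphosphonate anion made in situ converts the aldehyde into the terminal alkyne, chosen as a masked 1,1-disubstituted vinyl unit that survives the later osmylation.

Step 4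
Reactants: 6 racemic alkyne triol
Product: 7 C-6 (S)-O-methylmandelate of the alkyne triol with the ring configuration of the target
Conditions: (S)-O-methylmandelic acid (1.05 equiv), DCC, DMAP (cat.), CH2Cl2, −20 °C; chromatographic separation of the two diastereomers
Reagents that add atoms: (S)-2-methoxy-2-phenylacetic acid, CO[C@H](C(=O)O)c1ccccc1
Why: Steglich esterification at the equatorial, less hindered C-6 hydroxyl (the C-1 hydroxyl is axial beside the quaternary carbinol and the C-2 hydroxyl is tertiary) turns the racemate into two diastereomeric esters (classical resolution through covalent diastereomers), of which the one with the target ring configuration is carried on with the auxiliary serving as the C-6 protecting group.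

Step 5
Reactants: 7 C-6 mandelate diol
Product: 8 β,γ-unsaturated α-hydroxy ketone (C-1 ketone)
Conditions: Dess–Martin periodinane, CH2Cl2, 0 °C to rt
Reagents that add atoms: none
Why: Dess–Martin oxidation of the only secondary alcohol left gives the C-1 ketone, the tertiary C-2 hydroxyl being inert and no stereocenter being formed.

Step 6
Reactants: 8 cyclohexenone
Product: 9 C-3/C-4 cis-diol
Conditions: OsO4 (2 mol %), NMO, acetone/H2O, rt
Reagents that add atoms: N-methylmorpholine N-oxide, C[N+]1([O-])CCOCC1; water, O
Why: Upjohn cis-dihydroxylation: in the half-chair with the C-5 and C-6 substituents equatorial the tertiary C-2 hydroxyl is pseudoaxial on the lower face, so OsO4 should add to the C-3=C-4 alkene anti to this allylic oxygen and anti to the C-5 alkynyl group (Kishi's rule), which places both new hydroxyls cis to each other and trans to the C-5 substituent, while the alkyne reacts far more slowly.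

Step 7
Reactants: 9 cis-diol
Product: 10 C-4 triethylsilyl ether
Conditions: Et3SiCl (1.05 equiv), imidazole, CH2Cl2, −40 °C
Reagents that add atoms: chlorotriethylsilane, CC[Si](Cl)(CC)CC
Why: Selective silylation of the equatorial C-4 hydroxyl, which sits between two CH carbons, over the axial neopentylic C-3 hydroxyl and the tertiary C-2 hydroxyl.

Step 8
Reactants: 10 alkyne
Product: 11 geminal vinylsilane (C-5 bears a 1-(triethylsilyl)vinyl group)
Conditions: [Cp*Ru(MeCN)3]PF6 (5 mol %), Et3SiH, CH2Cl2, 0 °C to rt
Reagents that add atoms: triethylsilane, CC[SiH](CC)CC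
Why: Ruthenium-catalysed Markovnikov (geminal) hydrosilylation of a terminal alkyne (Trost), which places silicon on the internal carbon and tolerates free hydroxyls, the ketone and the ester.

Step 9
Reactants: 11 vinylsilane
Product: 12 2-iodoalkene (C-5 bears a 1-iodovinyl group)
Conditions: NIS, 2,6-lutidine (cat.), (CF3)2CHOH/CH2Cl2, 0 °C
Reagents that add atoms: N-iodosuccinimide, O=C1CCC(=O)N1I
Why: Iododesilylation (ipso substitution of the vinylsilane by electrophilic iodine) gives the 1,1-disubstituted vinyl iodide without moving the double bond.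

Step 10
Reactants: 12 vinyl iodide
Product: 13 2-substituted acrolein (C-5 bears a 3-oxoprop-1-en-2-yl group)
Conditions: Pd(PPh3)4 (5 mol %), CO (1 atm), Bu3SnH (slow addition), THF, 50 °C
Reagents that add atoms: carbon monoxide, [C-]#[O+]
Why: Palladium-catalysed reductive carbonylation (formylation) of a vinyl iodide by oxidative addition, CO insertion and hydride transfer from Bu3SnH, under neutral conditions that leave the α-acyloxy ketone alone.

Step 11
Reactants: 13 enal
Product: 14 (2′S)-homoallylic alcohol
Conditions: (−)-Ipc2B(allyl) from (+)-α-pinene (salt-free, 2.5 equiv), Et2O, −78 °C; then HOCH2CH2NH2, rt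
Reagents that add atoms: (−)-B-allyldiisopinocampheylborane, C=CCB([C@H]1[C@H](C)[C@H]2C[C@@H](C1)C2(C)C)[C@H]1[C@H](C)[C@H]2C[C@@H](C1)C2(C)C
Why: Brown asymmetric allylboration through a chair-like six-membered transition state in which the reagent from (+)-α-pinene adds to the Si face of the aldehyde, so the new C-2′ carbinol is set to S by reagent control while the hindered C-1 ketone does not react at −78 °C.

Step 12
Reactants: 14 terminal alkene
Product: 15 trisubstituted alkene (2-methylprop-1-enyl end group)
Conditions: second-generation Grubbs catalyst (5 mol %), 2-methylbut-2-ene/CH2Cl2, 40 °C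
Reagents that add atoms: 2-methylbut-2-ene, CC=C(C)C
Why: Olefin cross-metathesis with 2-methylbut-2-ene converts the terminal vinyl group into the trisubstituted alkene, the 1,1-disubstituted alkene next to the ring being too hindered to take part.

Step 13
Reactants: 15 C-6 mandelate
Product: 16 3,6,2′-triol (C-4 silyl ether kept)
Conditions: K2CO3 (0.2 equiv), MeOH, −10 °C
Reagents that add atoms: none
Why: Base-catalysed transesterification (methanolysis) of the α-methoxy ester, which is further activated by the neighbouring ketone and should cleave under conditions that leave the silyl ether in place, C-6 keeping the equatorial configuration that is also the thermodynamically preferred one.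

Step 14
Reactants: 16 triol
Product: 17 3,6,2′-tris-angelate
Conditions: angelic acid, 2,4,6-trichlorobenzoyl chloride, Et3N, toluene, rt; then 16, 75 °C
Reagents that add atoms: angelic acid ((Z)-2-methylbut-2-enoic acid), C/C=C(/C)C(=O)O
Why: Yamaguchi-type esterification through the mixed anhydride of angelic acid and 2,4,6-trichlorobenzoic acid, run without a nucleophilic catalyst to avoid Z-to-E isomerization, should acylate the three secondary hydroxyls while the tertiary C-2 hydroxyl stays free.

Step 15
Reactants: 17 tris-angelate
Product: 18 (4′S)-epoxide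
Conditions: ent-Shi ketone (L-fructose-derived, 30 mol %), KHSO5 (as Oxone), K2CO3, Bu4NHSO4 (cat.), MeCN/CH2(OMe)2/H2O, pH 10.5, 0 °C
Reagents that add atoms: potassium peroxymonosulfate, [K+].[O-]S(=O)(=O)OO
Why: Shi asymmetric epoxidation, in which the chiral dioxirane attacks the electron-rich trisubstituted alkene through a spiro transition state and the L-series ketone delivers oxygen to the face that gives the (S)-epoxide, the 1,1-disubstituted alkene with its allylic ester and the three enoate alkenes being electron-poor and left untouched.

Step 16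
Reactants: 18 silyl ether
Product: 19 target CNP0145026.1
Conditions: HF·pyridine, pyridine, THF, 0 °C
Reagents that add atoms: none
Why: Fluoride-mediated cleavage of the triethylsilyl ether under buffered conditions frees the C-4 hydroxyl without opening the epoxide or moving the neighbouring angelate.

**Compound list**

1 | 6-methyl-2H-pyran-2-one | CC1=CC=CC(=O)O1 | starting material
2 | vinylene carbonate (1,3-dioxol-2-one) | O=C1OC=CO1 | starting material
3 | racemic endo adduct, 1-methyl-3-oxo-2-oxabicyclo[2.2.2]oct-5-ene-7,8-diyl carbonate, carbonate oxygens syn to the C5=C6 alkene and anti to the lactone bridge (SMILES of the enantiomer carried on) | O=C2[C@@H]1C=C[C@](C)(O2)[C@@H](O3)[C@H]1OC3=O | intermediate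
4 | racemic lactol, 3-hydroxy-1-methyl-2-oxabicyclo[2.2.2]oct-5-ene-7,8-diyl carbonate, anomeric mixture | OC2[C@@H]1C=C[C@](C)(O2)[C@@H](O3)[C@H]1OC3=O | intermediate
5 | racemic lactol triol, 1-methyl-2-oxabicyclo[2.2.2]oct-5-ene-3,7,8-triol (not isolated) | OC2[C@@H]1C=C[C@](C)(O2)[C@@H](O)[C@H]1O | intermediate
6 | racemic 4-ethynyl-1-methylcyclohex-5-ene-1,2,3-triol, 2-OH and 3-OH cis, 1-OH and ethynyl on the opposite face | C#C[C@@H]1C=C[C@](C)(O)[C@@H](O)[C@H]1O | intermediate
7 | C-6 (S)-2-methoxy-2-phenylacetate of the alkyne triol, ring configuration as in the target | C#C[C@@H]1C=C[C@](C)(O)[C@@H](O)[C@H]1OC(=O)[C@@H](OC)c1ccccc1 | intermediate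
8 | 5-ethynyl-2-hydroxy-2-methyl-6-[(S)-O-methylmandeloyloxy]cyclohex-3-en-1-one | C#C[C@@H]1C=C[C@](C)(O)C(=O)[C@H]1OC(=O)[C@@H](OC)c1ccccc1 | intermediate
9 | 5-ethynyl-2,3,4-trihydroxy-2-methyl-6-[(S)-O-methylmandeloyloxy]cyclohexan-1-one, 3-OH and 4-OH cis and trans to the ethynyl group | C#C[C@@H]1[C@@H](O)[C@@H](O)[C@](C)(O)C(=O)[C@H]1OC(=O)[C@@H](OC)c1ccccc1 | intermediate
10 | C-4 triethylsilyl ether of 9 | C#C[C@@H]1[C@@H](O[Si](CC)(CC)CC)[C@@H](O)[C@](C)(O)C(=O)[C@H]1OC(=O)[C@@H](OC)c1ccccc1 | intermediate
11 | 1-(triethylsilyl)vinyl compound | C=C([Si](CC)(CC)CC)[C@@H]1[C@@H](O[Si](CC)(CC)CC)[C@@H](O)[C@](C)(O)C(=O)[C@H]1OC(=O)[C@@H](OC)c1ccccc1 | intermediate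
12 | 1-iodovinyl compound | C=C(I)[C@@H]1[C@@H](O[Si](CC)(CC)CC)[C@@H](O)[C@](C)(O)C(=O)[C@H]1OC(=O)[C@@H](OC)c1ccccc1 | intermediate
13 | 2-substituted acrolein | C=C(C=O)[C@@H]1[C@@H](O[Si](CC)(CC)CC)[C@@H](O)[C@](C)(O)C(=O)[C@H]1OC(=O)[C@@H](OC)c1ccccc1 | intermediate
14 | (2′S)-homoallylic alcohol, C-5 bears (3S)-3-hydroxyhexa-1,5-dien-2-yl | C=C([C@@H]1[C@@H](O[Si](CC)(CC)CC)[C@@H](O)[C@](C)(O)C(=O)[C@H]1OC(=O)[C@@H](OC)c1ccccc1)[C@H](CC=C)O | intermediate
15 | C-5 bears (3S)-3-hydroxy-6-methylhepta-1,5-dien-2-yl | C=C([C@@H]1[C@@H](O[Si](CC)(CC)CC)[C@@H](O)[C@](C)(O)C(=O)[C@H]1OC(=O)[C@@H](OC)c1ccccc1)[C@H](CC=C(C)C)O | intermediate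
16 | 3,6,2′-triol, C-4 triethylsilyl ether, C-2 tertiary OH free | C=C([C@@H]1[C@@H](O[Si](CC)(CC)CC)[C@@H](O)[C@](C)(O)C(=O)[C@H]1O)[C@H](CC=C(C)C)O | intermediate
17 | 3,6,2′-tris-angelate, C-4 triethylsilyl ether | C=C([C@@H]1[C@@H](O[Si](CC)(CC)CC)[C@@H](OC(=O)/C(C)=C\C)[C@](C)(O)C(=O)[C@H]1OC(=O)/C(C)=C\C)[C@H](CC=C(C)C)OC(=O)/C(C)=C\C | intermediate
18 | (4′S)-epoxide of 17 | C=C([C@@H]1[C@@H](O[Si](CC)(CC)CC)[C@@H](OC(=O)/C(C)=C\C)[C@](C)(O)C(=O)[C@H]1OC(=O)/C(C)=C\C)[C@H](C[C@@H]1OC1(C)C)OC(=O)/C(C)=C\C | intermediate
19 | CNP0145026.1, (2S,3R,4R,5R,6S)-3,6-bis(angeloyloxy)-5-[(3S)-3-(angeloyloxy)-4-((2S)-3,3-dimethyloxiran-2-yl)but-1-en-2-yl]-2,4-dihydroxy-2-methylcyclohexan-1-one | C=C([C@@H]1[C@@H](O)[C@@H](OC(=O)/C(C)=C\C)[C@](C)(O)C(=O)[C@H]1OC(=O)/C(C)=C\C)[C@H](C[C@@H]1OC1(C)C)OC(=O)/C(C)=C\C | target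

**Totals**

Total step count: 16.
Longest linear sequence: 16 steps (1 to 19).

**Three steps most likely to fail**

Step 1. The unactivated pyranone may react too slowly with a weak dienophile, the adduct may lose CO2 by cycloreversion, and endo selectivity may erode. Fallback: setting out from 1, bromination and dehydrobromination (Br2, CH2Cl2, then Et3N) gives 3-bromo-6-methyl-2H-pyran-2-one F1, a more reactive ambiphilic diene. Its cycloaddition with 2 (toluene, 90 °C) gives the racemic bridgehead bromo lactone carbonate F2, and radical debromination at the bridgehead (Bu3SnH, AIBN, benzene, 80 °C), which cannot change the configuration, comes back to the route at 3.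

Step 3. In the open hydroxy aldehyde the ring double bond may migrate into conjugation, or C-5 may epimerize under the basic protic conditions, before the aldehyde is trapped. Fallback: setting out from 4, the homologation is run under aprotic, kinetic conditions with lithiated trimethylsilyldiazomethane (Me3SiCHN2, n-BuLi, THF, −78 °C; Colvin rearrangement) to give the racemic ethynyl cyclohexenol cyclic carbonate F3. The carbonate is then cleaved in a separate operation (K2CO3 cat., MeOH, 0 °C), which comes back to the route at 6.

Step 14. Acylation of the axial, neopentylic C-3 hydroxyl may stay incomplete, and the angelate may isomerize from Z to E under forcing conditions. Fallback: setting out from 16, the two accessible hydroxyls are esterified first with the same mixed anhydride at room temperature to give the 6,2′-bis-angelate with free C-3 hydroxyl F4. The C-3 hydroxyl is then converted into its lithium alkoxide (LiN(SiMe3)2, THF, −78 °C) and acylated with angelic anhydride, an acyl transfer to a metal alkoxide that is known to keep the Z geometry, which comes back to the route at 17.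

**Further compounds**

F1 | step 1 | 3-bromo-6-methyl-2H-pyran-2-one | CC1=CC=C(Br)C(=O)O1
F2 | step 1 | racemic 4-bromo-1-methyl-3-oxo-2-oxabicyclo[2.2.2]oct-5-ene-7,8-diyl carbonate (endo) | O=C2[C@]1(Br)C=C[C@](C)(O2)[C@@H](O3)[C@H]1OC3=O
F3 | step 3 | racemic ethynyl cyclohexenol cyclic carbonate (C-1/C-6 carbonate, C-2 OH free) | C#C[C@@H]1C=C[C@](C)(O)[C@@H](O2)[C@H]1OC2=O
F4 | step 14 | 6,2′-bis-angelate with free C-3 hydroxyl, C-4 triethylsilyl ether | C=C([C@@H]1[C@@H](O[Si](CC)(CC)CC)[C@@H](O)[C@](C)(O)C(=O)[C@H]1OC(=O)/C(C)=C\C)[C@H](CC=C(C)C)OC(=O)/C(C)=C\C
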